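Read the ceiling first.

in all of them: electrophile 1.5 M
- teal: nucleophile 3 M; solid base 0.45 M; temperature 35 °C; the very flask that is asked about, followed so far
- ochre: nucleophile 3 M; solid base 0.45 M; temperature 30 °C; run made earlier
- flask: nucleophile 3.00 M; solid base 0.450 M; temperature 35 °C; time 40 h

- teal (time / h: target / %): 6.00: 36.4; 12.0: 42.5; 20.0: 44.8; 25.0: 46.7
- ochre (time / h: target / %): 6.00: 32.4; 12.0: 39.3; 20.0: 40.1; 25.0: 40.8

(readings scatter by 1 percentage point)

- beta: at 40 h take out 90% of the target then present, then wait 3.0 d
- zeta: at 40 h raise the temperature by 25 K, then wait 3.0 d
- gamma: change nothing and wait 3.0 d more

- target, in percent of the electrophile first charged, at 40 h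
- the remedy with the largest gain of target, or "none" below 2 percentage points (beta / zeta / gamma / none)
- target present, with what was taken out counted in, in percent of the electrophile first charged, after beta
- target present, with what was taken out counted in, in percent of the electrophile first charged, after gamma

- given per volume of solution although it is solid: solid base
- removed target is counted in
- at the start none of the solid base is in solution

The asked flask is the teal run carried on. Its target climbs fast and then bends. This reckoning assumes that both reagents fall by the same share of their own charge; second-order consumption then makes 1/c(electrophile) grow linearly in time and gives a hyperbola, so it puts one through the first and last teal readings: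

y = Y·t/(t + τ), with Y = 51.3% and τ = 2.45 h

Y is the ceiling share: the part of the converted electrophile that stands as target once conversion is over. The reckoning reads it as a reversible split between the target and another form. The teal readings never fall, so the split is taken to keep pace with conversion.

The ladder then runs upward from τ. On this curve the target stands at half of Y at τ. The last teal reading, at 25.0 h, lies at ten times τ, on the flat part of the curve. The asked time is 16.3 lifetimes, which gives:

now = Y·t/(t + τ) = 48.3%

gamma = 50.2%

Under beta, the share taken out is banked, and the rest of the charge, taken here as fully converted by the end of the wait, splits again at Y: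

beta = x·now + Y·(1 − x·now) = 72.5%

Zeta stays unpriced here, since the ochre run offers one short temperature step. Beta is this reckoning's choice, ahead of the about 70% that the forecast expects from zeta.

The forecast gives now 47%, g1 62%, g3 48.5% and best zeta. “Zeta looks best, though the extrapolation is uncertain.”

The simulation gives now 49.1%, g1 72.3%, g3 51.7% and best beta, with gains of 23 percentage points for beta, 17 points for zeta and 2.6 points for gamma.

    acid set free + free base ⇌ salt of the base (K = 1.50 /M, k = 0.110 /M/min, Ea = 65.0 kJ/mol, ΔH = −79.0 kJ/mol)
    target ⇌ isomer of the product (K = 0.880, k = 0.00660 /min, Ea = 106 kJ/mol, ΔH = −18.0 kJ/mol)
    solid base ⇌ free base, rate k3*(cs3 - [free base]) while solid is left; crystals form when [free base] > cs3 (solubility = 0.380 M, k = 0.00110 /min)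
    nucleophile + acid set free ⇌ protonated nucleophile, settled at all times (K = 2100 /M, ΔH = 30.0 kJ/mol)
    electrophile + nucleophile → acid set free + target (k = 0.00160 /M/min, Ea = 90.0 kJ/mol)
    (constants at 35 °C)

At 40.0 h the asked flask holds 49.1% target beside 43.0% isomer of the product with 7.9% of its electrophile left, so Y on the converted part gives 47.2%, and the relaxation half-life of target and isomer of the product, 0.819 h, is shorter than the time. The repeat at 20 °C still holds 34% of its electrophile at 40.0 h, so Y, read at 35 °C, gives 33.9% on the converted part, and that flask stands at 35.0%.

Readings and results come from a simulation with constants of no real substance; scatter was added.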